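**Retrosynthetic overview**

1. The target is a depsidone with a 2,2-dimethylchromanone fused at C7/C8 (numbering used throughout: ring A = C1–C4, C4a, C11a; ether O5; ring B = C5a, C6–C9, C9a; lactone O10–C11). The last disconnections are the ring A O–ethyl bond, the chromanone (3,3-dimethylacrylic acid onto C8 and the C7 hydroxyl) and the acetal and acetonide protecting groups.
2. Feature used: the six carbons of ring A fall into three adjacent pairs. C11a/C1 (lactone carbonyl and methyl) is a but-2-ynoate, C4a/C4 (ether oxygen O5 and formyl carbon) is an aryl ynol ether acetal, and C3/C2 (phenol oxygen and H) is ethoxyacetylene. Donor- and acceptor-bearing carbons therefore alternate round the ring, and the first two pairs already hang on the neighbouring oxygens O10 and O5 of ring B.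
3. Key disconnection: a [2+2+2] alkyne cyclotrimerisation that forms C11a–C4a, C4–C3 and C2–C1 and so closes ring A and the seven-membered dioxepinone in one operation, from a ring B tethered diyne and ethoxyacetylene.
4. The diyne comes from 5-methylpyrogallol. An acetonide masks the C6/C7 oxygens, ortho-formylation then Baeyer–Villiger oxidation tells the O5 and O10 oxygens apart, the O5 phenol becomes the ynol ether through a dichlorovinyl ether, and the O10 phenol is acylated last.
5. Ring order: ring B (purchased) → ring A together with the dioxepinone (step 8) → pyranone ring of the chromanone (step 10).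

Key step: step 8

Remark: the target has no stereocentre; the only stereo element on the way, the E double bond of the dichlorovinyl ether, disappears in step 6, so racemic BINAP is sufficient.
Remark: 5-methylpyrogallol is assumed to be purchased (it is the tri-O-demethylation product of 3,4,5-trimethoxytoluene); the formyl group is carried as a diethyl acetal because its carbon is delivered by diethyl phenyl orthoformate.

**Route**

Step 1
Reactants: 1 5-methylbenzene-1,2,3-triol (5-methylpyrogallol)
Product: 2 2,2,6-trimethyl-1,3-benzodioxol-4-ol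
Conditions: Me2C(OMe)2, p-TsOH·H2O (cat.), toluene, reflux, MeOH removed over 4 Å MS
Reagents that add atoms: 2,2-dimethoxypropane, COC(C)(C)OC
Why: Acid-catalysed transketalisation (acetonide formation) across one vicinal pair of hydroxyls; the triol is symmetric, so either pair gives the same 1,3-benzodioxole and one phenol stays free.

Step 2
Reactants: 2 2,2,6-trimethyl-1,3-benzodioxol-4-ol
Product: 3 4-hydroxy-2,2,6-trimethyl-1,3-benzodioxole-5-carbaldehyde
Conditions: MgCl2, Et3N, (CH2O)n, MeCN, reflux; aq. HCl
Reagents that add atoms: paraformaldehyde (formaldehyde), C=O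
Why: Magnesium-mediated ortho-formylation of phenols (Casnati–Skattebøl) delivers formaldehyde within the magnesium phenoxide chelate, so only C5, the single free ortho position, is formylated and the free para position is left alone.

Step 3
Reactants: 3 4-hydroxy-2,2,6-trimethyl-1,3-benzodioxole-5-carbaldehyde; 4 trichloroethylene
Product: 6 4-[(E)-1,2-dichlorovinyloxy]-2,2,6-trimethyl-1,3-benzodioxole-5-carbaldehyde, via dichloroacetylene 5 (not isolated)
Conditions: K2CO3, DMF, 70 °C, N2
Reagents that add atoms: none
Why: Base-induced dehydrochlorination of trichloroethylene gives dichloroacetylene, to which the phenoxide adds (the standard preparation of aryl 1,2-dichlorovinyl ethers); anti addition should give the E isomer, whose geometry is of no consequence later.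

Step 4
Reactants: 6 4-[(E)-1,2-dichlorovinyloxy]-2,2,6-trimethyl-1,3-benzodioxole-5-carbaldehyde
Product: 8 4-[(E)-1,2-dichlorovinyloxy]-2,2,6-trimethyl-1,3-benzodioxol-5-ol, via aryl formate 7 (not isolated)
Conditions: mCPBA, NaHCO3, CH2Cl2, 0 °C to rt; then K2CO3 (cat.), MeOH, 0 °C
Reagents that add atoms: mCPBA, OOC(=O)c1cccc(Cl)c1
Why: Baeyer–Villiger (Dakin-type) oxidation of a benzaldehyde with ortho and para oxygen donors proceeds by aryl migration to the formate, which mild methanolysis cleaves, while the electron-poor dichlorovinyl ether should resist the peracid.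

Step 5
Reactants: 8 4-[(E)-1,2-dichlorovinyloxy]-2,2,6-trimethyl-1,3-benzodioxol-5-ol
Product: 9 tert-butyl{[4-[(E)-1,2-dichlorovinyloxy]-2,2,6-trimethyl-1,3-benzodioxol-5-yl]oxy}dimethylsilane
Conditions: TBSCl, imidazole, DMF, rt
Reagents that add atoms: TBSCl, CC(C)(C)[Si](C)(C)Cl
Why: Standard silylation of a phenol gives an ether that withstands n-BuLi and later leaves with fluoride under non-acidic conditions.

Step 6
Reactants: 9 tert-butyl{[4-[(E)-1,2-dichlorovinyloxy]-2,2,6-trimethyl-1,3-benzodioxol-5-yl]oxy}dimethylsilane; 10 diethyl phenyl orthoformate [(diethoxymethoxy)benzene]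
Product: 13 tert-butyl{[4-(3,3-diethoxyprop-1-ynyloxy)-2,2,6-trimethyl-1,3-benzodioxol-5-yl]oxy}dimethylsilane, via lithium aryloxyacetylide 11 (not isolated), via aryloxyethynylmagnesium bromide 12 (not isolated)
Conditions: n-BuLi (2.1 equiv), Et2O, −78 to −40 °C; MgBr2·OEt2, −40 to 0 °C; 10, 0 °C to rt; aq. NaHCO3, Et3N-deactivated silica
Reagents that add atoms: none
Why: n-BuLi turns the 1,2-dichlorovinyl ether into the lithium aryloxyacetylide by dehydrochlorination and chlorine–lithium exchange, and after transmetalation the alkynyl Grignard reagent displaces phenoxide from the mixed orthoformate (Bodroux–Chichibabin acetal synthesis) under wholly non-acidic conditions that spare the ynol ether.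

Step 7
Reactants: 13 tert-butyl{[4-(3,3-diethoxyprop-1-ynyloxy)-2,2,6-trimethyl-1,3-benzodioxol-5-yl]oxy}dimethylsilane; 14 but-2-ynoic acid
Product: 17 4-(3,3-diethoxyprop-1-ynyloxy)-2,2,6-trimethyl-1,3-benzodioxol-5-yl but-2-ynoate, via but-2-ynoic anhydride 15 (not isolated), via tetrabutylammonium phenoxide 16 (not isolated)
Conditions: 14, DCC (0.5 equiv), CH2Cl2, 0 °C, filtered; 13, TBAF (1.0 equiv, dried THF solution), THF, −40 °C, then the anhydride solution, −40 to 0 °C
Reagents that add atoms: none
Why: Carbodiimide dehydration gives the symmetrical anhydride, and fluoride cleavage of the aryl silyl ether releases a phenoxide that the anhydride acylates at once (desilylative acylation), so neither a free carboxylic acid, which would add across the ynol ether, nor a long-lived phenoxide next to it is present.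

Step 8
Reactants: 17 4-(3,3-diethoxyprop-1-ynyloxy)-2,2,6-trimethyl-1,3-benzodioxol-5-yl but-2-ynoate; 18 ethoxyacetylene
Product: 19 4-(diethoxymethyl)-3-ethoxy-1,9-dimethyl-6,7-(propane-2,2-diyldioxy)-11H-dibenzo[b,e][1,4]dioxepin-11-one
Conditions: [Rh(cod)2]BF4 (10 mol %), rac-BINAP (10 mol %), H2 then Ar, CH2Cl2, rt; 17 and 18 (3 equiv) added slowly by syringe pump, final 0.01 M
Reagents that add atoms: none
Why: Proposed new method: cationic monovalent rhodium bearing BINAP is expected to couple ethoxyacetylene 18 oxidatively with the but-2-ynoate (its nucleophilic CH carbon bonding to the electrophilic methyl-bearing carbon) to give a rhodacyclopentadiene, into whose rhodium–carbon bond next to the ester carbonyl the tethered aryloxyalkyne inserts through its oxygen-bearing carbon, and reductive elimination then joins the acetal-bearing and ethoxy-bearing carbons; oxidative coupling of the two tethered alkynes first, followed by insertion of 18, would lead to the same arene. The closest known reaction type is the [2+2+2] cycloaddition of ester-linked 1,6-diynes with monoalkynes under cationic monovalent rhodium/BINAP catalysis, a catalyst that also accepts aryl ethynyl ethers, whereas a 1,8-diyne with a seven-membered tether ring and an internal aryl ynol ether partner is not covered by it. Ring A closes by [2+2+2] annulation, its last bond formed by reductive elimination from a seven-membered rhodacycle, and the dioxepinone closes through the C11a–C4a bond in a seven-membered mode that is exo to both triple bonds, helped by the rigid ortho-phenylene unit of ring B that holds the ester and ether arms side by side. No stereocentre is created. The step needs cross-trimerisation instead of homotrimerisation of 18 and a single orientation of 18 (ethoxy carbon next to the acetal carbon), and both follow from the alternating polarity of the three alkynes (acceptor ynoate between two donor ynol ethers), which pairs every nucleophilic alkyne carbon with an electrophilic one, with slow addition at high dilution as a further safeguard.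

Step 9
Reactants: 19 4-(diethoxymethyl)-3-ethoxy-1,9-dimethyl-6,7-(propane-2,2-diyldioxy)-11H-dibenzo[b,e][1,4]dioxepin-11-one
Product: 21 3-ethoxy-6,7-dihydroxy-1,9-dimethyl-11-oxo-11H-dibenzo[b,e][1,4]dioxepine-4-carbaldehyde, via aldehyde acetonide 20 (not isolated)
Conditions: TFA/H2O (9:1), rt to 40 °C, Ar
Reagents that add atoms: water, O
Why: Acid-catalysed hydrolysis removes the diethyl acetal first and the catechol isopropylidene ketal next, while the aryl ethyl ether, the diaryl ether and the lactone are stable to aqueous acid.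

Step 10
Reactants: 21 3-ethoxy-6,7-dihydroxy-1,9-dimethyl-11-oxo-11H-dibenzo[b,e][1,4]dioxepine-4-carbaldehyde; 22 3,3-dimethylacrylic acid
Product: 24 3-ethoxy-6-hydroxy-1,9-dimethyl-11-oxo-dibenzo[b,e][1,4]dioxepine-4-carbaldehyde carrying a 2,2-dimethyl-2,3-dihydropyran-4-one ring fused at C7 (ring O) and C8 (C=O), via ortho-hydroxyaryl enone 23 (not isolated)
Conditions: P2O5 in MeSO3H (Eaton's reagent), 60 °C
Reagents that add atoms: none
Why: Friedel–Crafts acylation at C8, the only free position of the electron-rich ring B (ortho to the C7 hydroxyl, para to O5), followed by oxa-Michael closure of the C7 hydroxyl onto the enone is the standard chromanone annulation of pyrogallol-type phenols, and ring A, deactivated by formyl and lactone carbonyl and lacking a free hydroxyl, cannot form a second chromanone.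

Step 11
Reactants: 24 the chromanone-fused 3-ethoxy depsidone aldehyde
Product: 25 target CNP0271978.0 (3,6-dihydroxy-1,9-dimethyl-11-oxo-dibenzo[b,e][1,4]dioxepine-4-carbaldehyde with the 2,2-dimethyl-2,3-dihydropyran-4-one ring fused at C7/C8)
Conditions: BCl3 (4 equiv), CH2Cl2, −78 to 0 °C; then H2O
Reagents that add atoms: none
Why: Boron trichloride cleaves alkyl aryl ethers ortho to a carbonyl group selectively through a six-membered boron chelate between the formyl and ether oxygens, and the diaryl ether, the lactone and the chromanone ring ether should survive at low temperature.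

**Compound list**

1 | 5-methylbenzene-1,2,3-triol (5-methylpyrogallol) | Cc1cc(O)c(O)c(O)c1 | starting material
2 | 2,2,6-trimethyl-1,3-benzodioxol-4-ol | Cc1cc(O)c2c(c1)OC(C)(C)O2 | intermediate
3 | 4-hydroxy-2,2,6-trimethyl-1,3-benzodioxole-5-carbaldehyde | Cc1cc2c(c(O)c1C=O)OC(C)(C)O2 | intermediate
4 | trichloroethylene | ClC=C(Cl)Cl | starting material
5 | dichloroacetylene | ClC#CCl | intermediate
6 | 4-[(E)-1,2-dichlorovinyloxy]-2,2,6-trimethyl-1,3-benzodioxole-5-carbaldehyde | Cl/C=C(/Cl)Oc1c(C=O)c(C)cc2c1OC(C)(C)O2 | intermediate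
7 | 4-[(E)-1,2-dichlorovinyloxy]-2,2,6-trimethyl-1,3-benzodioxol-5-yl formate | Cl/C=C(/Cl)Oc1c(OC=O)c(C)cc2c1OC(C)(C)O2 | intermediate
8 | 4-[(E)-1,2-dichlorovinyloxy]-2,2,6-trimethyl-1,3-benzodioxol-5-ol | Cl/C=C(/Cl)Oc1c(O)c(C)cc2c1OC(C)(C)O2 | intermediate
9 | tert-butyl{[4-[(E)-1,2-dichlorovinyloxy]-2,2,6-trimethyl-1,3-benzodioxol-5-yl]oxy}dimethylsilane | Cl/C=C(/Cl)Oc1c(O[Si](C)(C)C(C)(C)C)c(C)cc2c1OC(C)(C)O2 | intermediate
10 | diethyl phenyl orthoformate [(diethoxymethoxy)benzene] | CCOC(OCC)Oc1ccccc1 | starting material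
11 | {[5-(tert-butyldimethylsilyloxy)-2,2,6-trimethyl-1,3-benzodioxol-4-yl]oxy}ethynyllithium | [Li]C#COc1c(O[Si](C)(C)C(C)(C)C)c(C)cc2c1OC(C)(C)O2 | intermediate
12 | {[5-(tert-butyldimethylsilyloxy)-2,2,6-trimethyl-1,3-benzodioxol-4-yl]oxy}ethynylmagnesium bromide | Br[Mg]C#COc1c(O[Si](C)(C)C(C)(C)C)c(C)cc2c1OC(C)(C)O2 | intermediate
13 | tert-butyl{[4-(3,3-diethoxyprop-1-ynyloxy)-2,2,6-trimethyl-1,3-benzodioxol-5-yl]oxy}dimethylsilane | CCOC(OCC)C#COc1c(O[Si](C)(C)C(C)(C)C)c(C)cc2c1OC(C)(C)O2 | intermediate
14 | but-2-ynoic acid | CC#CC(=O)O | starting material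
15 | but-2-ynoic anhydride | CC#CC(=O)OC(=O)C#CC | intermediate
16 | tetrabutylammonium 4-(3,3-diethoxyprop-1-ynyloxy)-2,2,6-trimethyl-1,3-benzodioxol-5-olate | CCOC(OCC)C#COc1c([O-])c(C)cc2c1OC(C)(C)O2.CCCC[N+](CCCC)(CCCC)CCCC | intermediate
17 | 4-(3,3-diethoxyprop-1-ynyloxy)-2,2,6-trimethyl-1,3-benzodioxol-5-yl but-2-ynoate | CC#CC(=O)Oc1c(C)cc2c(c1OC#CC(OCC)OCC)OC(C)(C)O2 | intermediate
18 | ethoxyacetylene | C#COCC | starting material
19 | 4-(diethoxymethyl)-3-ethoxy-1,9-dimethyl-6,7-(propane-2,2-diyldioxy)-11H-dibenzo[b,e][1,4]dioxepin-11-one | Cc1cc(OCC)c(C(OCC)OCC)c2c1C(=O)Oc1c(C)cc3c(c1O2)OC(C)(C)O3 | intermediate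
20 | 3-ethoxy-1,9-dimethyl-11-oxo-6,7-(propane-2,2-diyldioxy)-11H-dibenzo[b,e][1,4]dioxepine-4-carbaldehyde | Cc1cc(OCC)c(C=O)c2c1C(=O)Oc1c(C)cc3c(c1O2)OC(C)(C)O3 | intermediate
21 | 3-ethoxy-6,7-dihydroxy-1,9-dimethyl-11-oxo-11H-dibenzo[b,e][1,4]dioxepine-4-carbaldehyde | Cc1cc(OCC)c(C=O)c2c1C(=O)Oc1c(C)cc(O)c(O)c1O2 | intermediate
22 | 3,3-dimethylacrylic acid (3-methylbut-2-enoic acid) | CC(C)=CC(=O)O | starting material
23 | 3-ethoxy-6,7-dihydroxy-1,9-dimethyl-8-(3-methylbut-2-enoyl)-11-oxo-11H-dibenzo[b,e][1,4]dioxepine-4-carbaldehyde | Cc1cc(OCC)c(C=O)c2c1C(=O)Oc1c(C)c(C(=O)C=C(C)C)c(O)c(O)c1O2 | intermediate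
24 | 3-ethoxy-6-hydroxy-1,9-dimethyl-11-oxo-dibenzo[b,e][1,4]dioxepine-4-carbaldehyde with a 2,2-dimethyl-2,3-dihydropyran-4-one ring fused at C7 (ring O) and C8 (C=O) | Cc1cc(OCC)c(C=O)c2c1C(=O)Oc1c(C)c3c(c(O)c1O2)OC(C)(C)CC3=O | intermediate
25 | CNP0271978.0, the 3-hydroxy analogue of 24 | Cc1cc(O)c(C=O)c2c1C(=O)Oc1c(C)c3c(c(O)c1O2)OC(C)(C)CC3=O | target

Total step count: 11. Longest linear sequence: 11 steps (1 to 25).

**Steps most likely to fail**

Step 8. The seven-membered closure may lose to coupling of the ynoate of one molecule with the ynol ether of another (oligomerisation). Ethoxyacetylene may also homotrimerise or insert in the reverse orientation, and trace water may hydrate the ynol ether on the Lewis-acidic rhodium.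

Fallback by known chemistry, from 3 back to 20, a classical depside/intramolecular SNAr assembly:
- Benzylation of 3 (BnBr, K2CO3, DMF) would give 4-(benzyloxy)-2,2,6-trimethyl-1,3-benzodioxole-5-carbaldehyde F1. Baeyer–Villiger oxidation and methanolysis under the conditions of step 4 would then give 4-(benzyloxy)-2,2,6-trimethyl-1,3-benzodioxol-5-ol F2.
- Ring A is brought in as a preformed arene. Commercial 2,6-difluoro-4-methylbenzaldehyde with NaOEt (1 equiv, EtOH) gives 2-ethoxy-6-fluoro-4-methylbenzaldehyde F3; the two fluorides are equivalent. In situ protection of the formyl group as a lithium α-amino alkoxide, deprotonation next to fluorine with lithium 2,2,6,6-tetramethylpiperidide and a CO2 quench then give 4-ethoxy-2-fluoro-3-formyl-6-methylbenzoic acid F4.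
- Esterification of F4 with F2 by the trifluoroacetic anhydride method gives the depside 4-(benzyloxy)-2,2,6-trimethyl-1,3-benzodioxol-5-yl 4-ethoxy-2-fluoro-3-formyl-6-methylbenzoate F5. Hydrogenolysis (H2, Pd/C, EtOAc) frees the neighbouring phenol to give 4-hydroxy-2,2,6-trimethyl-1,3-benzodioxol-5-yl 4-ethoxy-2-fluoro-3-formyl-6-methylbenzoate F6.
- Cs2CO3 in DMF closes the dioxepinone by intramolecular SNAr at the fluoride flanked by the formyl and aroyl groups and gives 20. The 2,6-disubstituted aroyl group should resist the acyl shift to the neighbouring oxygen that would scramble ring B. The conditions of step 9 then lead on to 21.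

Step 6. The magnesium acetylide may react too slowly with the orthoformate, so that protonation or decomposition of the aryloxyacetylide on warming overtakes C–C bond formation, and the ynol ether acetal may be hydrated during isolation.

Fallback, from 9 back to 20, carrying the formyl carbon at the alcohol oxidation level:
- The acetylide 11, generated as in step 6, is trapped with paraformaldehyde, the most dependable electrophile for such acetylides. The lithium alkoxide is silylated in the same flask with TBDPSCl to give tert-butyl{[4-[3-(tert-butyldiphenylsilyloxy)prop-1-ynyloxy]-2,2,6-trimethyl-1,3-benzodioxol-5-yl]oxy}dimethylsilane F7.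
- Under the conditions of step 7 only the aryl silyl ether is cleaved and acylated, giving 4-[3-(tert-butyldiphenylsilyloxy)prop-1-ynyloxy]-2,2,6-trimethyl-1,3-benzodioxol-5-yl but-2-ynoate F8.
- The conditions of step 8 would give 4-[(tert-butyldiphenylsilyloxy)methyl]-3-ethoxy-1,9-dimethyl-6,7-(propane-2,2-diyldioxy)-11H-dibenzo[b,e][1,4]dioxepin-11-one F9.
- TBAF buffered with AcOH frees 3-ethoxy-4-(hydroxymethyl)-1,9-dimethyl-6,7-(propane-2,2-diyldioxy)-11H-dibenzo[b,e][1,4]dioxepin-11-one F10. MnO2 in CH2Cl2 oxidises this benzylic alcohol to 20 before the catechol is unmasked.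

Step 10. Acid-promoted condensation at the free formyl group, conjugate alkylation by the protonated acrylic acid (which ends in a dihydrocoumarin instead of the chromanone) or acylation of ring A at C2 may compete with the wanted acylation at C8.

Fallback, from 21 back to 24, separating acylation from ring closure:
- TiCl4-mediated ortho-acylation of the ring B catechol with commercial 3,3-dimethylacryloyl chloride (CH2Cl2, −20 to 0 °C) delivers the acyl group within a titanium phenoxide. It would give the enone 23 as an isolated compound under conditions too mild for condensation at the formyl group or for alkylation.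
- A catalytic amount of DBU in THF then closes the pyranone by oxa-Michael addition to give 24.
- This fallback makes no compound outside the list (F0).

**Further compounds**

F1 | step 8 | 4-(benzyloxy)-2,2,6-trimethyl-1,3-benzodioxole-5-carbaldehyde | Cc1cc2c(c(OCc3ccccc3)c1C=O)OC(C)(C)O2
F2 | step 8 | 4-(benzyloxy)-2,2,6-trimethyl-1,3-benzodioxol-5-ol | Cc1cc2c(c(OCc3ccccc3)c1O)OC(C)(C)O2
F3 | step 8 | 2-ethoxy-6-fluoro-4-methylbenzaldehyde | CCOc1cc(C)cc(F)c1C=O
F4 | step 8 | 4-ethoxy-2-fluoro-3-formyl-6-methylbenzoic acid | CCOc1cc(C)c(C(=O)O)c(F)c1C=O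
F5 | step 8 | 4-(benzyloxy)-2,2,6-trimethyl-1,3-benzodioxol-5-yl 4-ethoxy-2-fluoro-3-formyl-6-methylbenzoate | CCOc1cc(C)c(C(=O)Oc2c(C)cc3c(c2OCc2ccccc2)OC(C)(C)O3)c(F)c1C=O
F6 | step 8 | 4-hydroxy-2,2,6-trimethyl-1,3-benzodioxol-5-yl 4-ethoxy-2-fluoro-3-formyl-6-methylbenzoate | CCOc1cc(C)c(C(=O)Oc2c(C)cc3c(c2O)OC(C)(C)O3)c(F)c1C=O
F7 | step 6 | tert-butyl{[4-[3-(tert-butyldiphenylsilyloxy)prop-1-ynyloxy]-2,2,6-trimethyl-1,3-benzodioxol-5-yl]oxy}dimethylsilane | Cc1cc2c(c(OC#CCO[Si](c3ccccc3)(c3ccccc3)C(C)(C)C)c1O[Si](C)(C)C(C)(C)C)OC(C)(C)O2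
F8 | step 6 | 4-[3-(tert-butyldiphenylsilyloxy)prop-1-ynyloxy]-2,2,6-trimethyl-1,3-benzodioxol-5-yl but-2-ynoate | CC#CC(=O)Oc1c(C)cc2c(c1OC#CCO[Si](c1ccccc1)(c1ccccc1)C(C)(C)C)OC(C)(C)O2
F9 | step 6 | 4-[(tert-butyldiphenylsilyloxy)methyl]-3-ethoxy-1,9-dimethyl-6,7-(propane-2,2-diyldioxy)-11H-dibenzo[b,e][1,4]dioxepin-11-one | Cc1cc(OCC)c(CO[Si](c3ccccc3)(c3ccccc3)C(C)(C)C)c2c1C(=O)Oc1c(C)cc3c(c1O2)OC(C)(C)O3
F10 | step 6 | 3-ethoxy-4-(hydroxymethyl)-1,9-dimethyl-6,7-(propane-2,2-diyldioxy)-11H-dibenzo[b,e][1,4]dioxepin-11-one | Cc1cc(OCC)c(CO)c2c1C(=O)Oc1c(C)cc3c(c1O2)OC(C)(C)O3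
F0 | step 10 | none | none
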